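Decision: reagent is counted in pairs, taking double product to carry 2 reagent per starting material.

| setting | south | south-west | north-west | Sunday's | Tuesday's |
|---|---|---|---|---|---|
| starting material | 0.050 M | 0.050 M | 0.050 M | 0.050 M | 0.050 M |
| reagent | 0.047 M | 0.075 M | 0.089 M | 0.0600 M | 0.100 M |
| remark | run made earlier | run made earlier | run made earlier |  |  |
| time |  |  |  | 1.0 h | 1.0 h |

| run | time / min | double product / % | triple product / % |
|---|---|---|---|
| south | 5.00 | 19.5 | 0.1 |
| south | 15.0 | 27.1 | 0.7 |
| south | 30.0 | 22.6 | 0.2 |
| south | 40.0 | 19.3 | 0 |
| south | 60.0 | 13.3 | 0.5 |
| south-west | 12.0 | 49.5 | 0.4 |
| south-west | 25.0 | 45.6 | 1.1 |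
| south-west | 40.0 | 36.5 | 1.4 |
| south-west | 50.0 | 30.5 | 0.8 |
| south-west | 60.0 | 26.1 | 1.3 |
| north-west | 5.00 | 45.0 | 0.1 |
| north-west | 15.0 | 58.1 | 1.2 |
| north-west | 30.0 | 51.7 | 2.2 |
| north-west | 40.0 | 44.5 | 2.2 |
| north-west | 60.0 | 30.9 | 2.8 |

(readings scatter by 0.5 percentage points)

- the earlier runs were read with a standard deviation of 0.5 percentage points

1. which of these holds the largest part of the starting material at the end of Sunday's (triple product / double product / single product / starting material)
2. which of these holds the largest part of the starting material at the end of Tuesday's (triple product / double product / single product / starting material)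
3. double product at the end of Sunday's, in percent of the starting material charged

1. Let p be the reagent charge over 2 starting-material charges: 0.600 for Sunday's flask. Double product ever formed, I (fraction of the charge), then has a ceiling of p. Its statistical zero is p squared, the case of 2 independent sites.

2. The south run has p = 0.470. Its late readings fall at 0.0177 min⁻¹, which back-extrapolates to I = 0.384. The position, the distance of I above the statistical zero as a fraction of the way to the ceiling, reads 0.655.

3. Assume that lost double product keeps its reagent. Then single product = 2(p − I), and starting material is the remainder.

4. Turned round: single product leads starting material in Sunday's flask below a position of 0.444, and the south run reads higher. Carrying that reading over, Sunday's flask has I = 0.517, single product 0.166 and starting material 0.317, ahead of double product 0.179 after 1.0 h.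

5. Tuesday's flask has p = 1.00, where ceiling and zero meet: I = 1.00, so double product 0.346 leads starting material 0 and single product 0.

6. The forecast says single product for Sunday's, single product for Tuesday's and 19.8 % double product, reading the double product thus: “It seems to fall back first-order to single product”. The reckoning here differs: the lost form keeps its reagent.

7. The flasks give starting material on Sunday's, double product on Tuesday's and 18.5 % double product on Sunday's.

    starting material + reagent → single product (k = 3.96 L mol⁻¹ min⁻¹)
    reagent + single product → double product (k = 9.99 L mol⁻¹ min⁻¹)
    reagent + double product → triple product (k = 0.101 L mol⁻¹ min⁻¹)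
    double product → side product (k = 0.0187 min⁻¹)

In Sunday's flask double product was made while reagent, the limiting reagent, lasted: 99.3 % of that turnover lay behind it at 0.500 h, with reagent at 0.549 % of its own charge. The loss to side product went on taking double product from 32.0 % to 18.5 %, and for 4.0 h position 0.655 with the south fall gives 0.739 %, where the same flask holds 0.638 %.

(All runs come from a simulation for substances that don't exist, noise included.)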